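Two questions stood on the four flasks: the excess of X over E at the end, and how that row runs.

- excess of X over E at the end for north-west, north-east, north, west, in this order
- how the row runs (falls all the way / falls, then rises / rises, then falls / hardly changes / rises all the way)

| flask | Q | J | G | L | remark | time |
|---|---|---|---|---|---|---|
| epsilon | 0.83 M | 0.83 M | 2 equiv | 1.5 mol% | run made earlier |  |
| delta | 0.83 M | 0.83 M | 2 equiv | 15 mol% | run made earlier |  |
| north-west | 0.83 M | 0.83 M | 2.00 equiv | 2.5 mol% |  | 15 h |
| north-east | 0.83 M | 0.83 M | 2.00 equiv | 5 mol% |  | 15 h |
| north | 0.83 M | 0.83 M | 2.00 equiv | 10 mol% |  | 15 h |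
| west | 0.83 M | 0.83 M | 2.00 equiv | 20 mol% |  | 15 h |

- epsilon (time / h: X / %, E / %, Q / %): 0.667: 20.9, 9.3, 28.3; 1.33: 28.8, 14.4, 20.7; 3.00: 38.1, 17.8, 13.4; 8.00: 45.2, 24.8, 5.5
- delta (time / h: X / %, E / %, Q / %): 1.00: 41.9, 26.9, 6.0; 2.50: 46.5, 31.8, 4.1; 5.00: 46.3, 32.8, 3.6; 8.00: 47.1, 34.3, 2.9

(each reading ± 1 percentage point)

- L is single-handed; Q and J are mirror images of each other, charged as a racemate, each of them at the stated concentration
- an excess is the difference of the two amounts in percent of their sum
- "hardly changes" means that all values lie within two and a half points (for a concentration: within two and a half percent of the largest)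

I worked with the fraction left and not with the fraction made. Q and J were charged alike, so in the epsilon run at 3.00 h I had Q at 26.8% of its own charge and J, reckoned from E, at 64.4%. The logarithm of the first over the logarithm of the second is the selectivity factor, 2.99, a reading that carries the scatter. If one G and one L serve both enantiomers, their amounts cancel in this ratio. The excess is then the difference of the two fractions left over two minus their sum, and it is a function of the fraction of J left.

One number was not enough, since it gave the curve and not the place on it. Delta, with ten times the loading of epsilon, held Q at 6.0% after 1.00 h, and epsilon held 5.5% after 8.00 h, so I took loading times time as the place. In loading times time, the end of north-west then matched delta at 2.50 h, where delta's J, reckoned from E, stood at 36.4% of its charge, and the factor gave an excess of 19.9%. The end of north-east matched delta at 5.00 h, where delta's J stood at 34.4% of its charge, which gave an excess of 18.8%.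

The forecast, which differs from my two figures, gave 18.5%, 17%, 15% and 13.5%, a row that falls all the way: “Q runs out while J keeps creeping, so the excess falls steadily”.

The flasks gave 21.0%, 18.6%, 16.7% and 15.1%, a row that falls all the way, as forecast.

    G + L + Q → L + X (k = 0.938 M⁻² min⁻¹)
    G + L + J → L + E (k = 0.329 M⁻² min⁻¹)
    2 L → Z (k = 0.311 M⁻¹ min⁻¹)

West ended at 15.1%, and the same run without the passing of 2 L into Z gave 1.18%, so this catalyst death is the main reason for the excess that remained. At 15.0 h west held 1.06% of its L, with 28% of its J left, and at that place the factor gives an excess of 15.2%. For north-west, with 39% of its J left, the factor gives 21.3%.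

The runs come from a simulation from invented constants; noise was put on by code.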